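**Strategy.** The route rests on cutting the cyclohexene ring (C1–C6) across its C4=C5 double bond: both alkene carbons become CH2 groups bridged by sulfur in a seven-membered thiepane 1,1-dioxide. A Ramberg–Bäcklund ring contraction then extrudes SO2 and delivers the carbocycle and the C4=C5 alkene, flanked by the allylic oxygens at C3 and C6, in one operation, with quaternary C1, C2, C6 and a C3 epimer already set. The thiepane precursor is an acyclic 4,5-dibromide built by aldol union of D-tartrate acetonide (C5, C6, C1, C7) with (S)-glyceraldehyde acetonide (C2–C4). C3 is inverted at the end by Mitsunobu benzoylation.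

Key step: step 8

Remark: carbons carry the target's locants throughout (C1 quaternary carbinol, C2 CHOAc, C3 CHOBz, C4=C5, C6 CHOH, C7 exocyclic CH2O); (S)-glyceraldehyde acetonide is assumed to be bought and used freshly distilled.

**Step 1**
Reactants: 1 dimethyl (4S,5S)-2,2-dimethyl-1,3-dioxolane-4,5-dicarboxylate; 2 (S)-2,2-dimethyl-1,3-dioxolane-4-carbaldehyde
Product: 4 dimethyl (4R,5S)-4-[(S)-[(4S)-2,2-dimethyl-1,3-dioxolan-4-yl](hydroxy)methyl]-2,2-dimethyl-1,3-dioxolane-4,5-dicarboxylate, via lithium enolate 3 (not isolated)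
Conditions: LiN(iPr)2, THF, −78 °C; then 2, −78 °C; AcOH quench at −78 °C
Reagents that add atoms: none
Why: Aldol addition of a lithium ester enolate, in which the aldehyde enters the enolate face anti to the neighbouring CO2Me (sets quaternary C1 with C2 trans to C5 on the dioxolane) and the aldehyde reacts on its Felkin–Anh face (sets C2, 2,3-anti), so both partners use their intrinsically preferred faces.

**Step 2**
Reactants: 4 aldol adduct
Product: 5 (S)-[(4R,5R)-4,5-bis(hydroxymethyl)-2,2-dimethyl-1,3-dioxolan-4-yl][(4S)-2,2-dimethyl-1,3-dioxolan-4-yl]methanol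
Conditions: LiAlH4, THF, 0 °C
Reagents that add atoms: none
Why: Hydride reduction of both methyl esters to primary alcohols leaves the acetonides and all stereocentres untouched.

**Step 3**
Reactants: 5 triol bis-acetonide
Product: 6 (1S,2S)-1-[(4R,5R)-4,5-bis(hydroxymethyl)-2,2-dimethyl-1,3-dioxolan-4-yl]propane-1,2,3-triol
Conditions: AcOH–H2O (7:3), 40 °C
Reagents that add atoms: none
Why: Chemoselective acetal hydrolysis, since the terminal monosubstituted dioxolane is cleaved much faster than the trisubstituted internal one, as in the partial hydrolysis of hexitol triacetonides.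

**Step 4**
Reactants: 6 pentaol
Product: 7 (1S,2R)-3-bromo-1-[(4R,5S)-5-(bromomethyl)-4-(hydroxymethyl)-2,2-dimethyl-1,3-dioxolan-4-yl]propane-1,2-diol
Conditions: PPh3, CBr4, pyridine, 0 °C to rt
Reagents that add atoms: carbon tetrabromide, BrC(Br)(Br)Br
Why: Appel bromination, in which bromide displaces the alkoxyphosphonium ions of the two unhindered primary hydroxyls (C4, C5) by SN2, whereas the neopentyl C7 and the secondary C2/C3 oxygens cannot be displaced and return the alcohols on work-up.

**Step 5**
Reactants: 7 dibromo triol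
Product: 8 tris-TBS ether of 7 (C7, C2 and C3 oxygens silylated; C1 S, C2 S, C3 R, C6 S)
Conditions: TBSOTf, 2,6-lutidine, CH2Cl2, −40 to 0 °C
Reagents that add atoms: tert-butyldimethylsilyl triflate, CC(C)(C)[Si](C)(C)OS(=O)(=O)C(F)(F)F
Why: Silyl ether formation with a silyl triflate turns the three hydroxyls into base-stable poor leaving groups before any basic step, which also stops O7 from closing a tetrahydrofuran onto C5.

**Step 6**
Reactants: 8 tris-TBS dibromide
Product: 10 thiepane with sulfur between C4 and C5 (1,6-O-isopropylidene; 2,3,7-tris-O-TBS; C1 S, C2 S, C3 R, C6 S), via bromo thiolate 9 (not isolated)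
Conditions: Na2S·9H2O, DMF, 60 °C, high dilution
Reagents that add atoms: sodium sulfide, [Na+].[Na+].[S-2]
Why: Double SN2 thioetherification, in which sulfide displaces one primary bromide and the resulting thiolate closes the seven-membered ring by 7-exo-tet displacement of the other.

**Step 7**
Reactants: 10 thiepane
Product: 11 thiepane 1,1-dioxide (same substituents and configurations as 10)
Conditions: mCPBA (2.2 equiv), NaHCO3, CH2Cl2, 0 °C to rt
Reagents that add atoms: 3-chloroperbenzoic acid, OOC(=O)c1cccc(Cl)c1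
Why: Peracid oxidation of the sulfide to the sulfone, to which silyl ethers and the acetonide are inert.

**Step 8**
Reactants: 11 thiepane 1,1-dioxide
Product: 14 cyclohexene (C4=C5) carrying the trans-fused 1,6-O-isopropylidene acetal and TBS ethers at O2, O3 and O7 (C1 S, C2 S, C3 S, C6 R), via α-bromo sulfone 12 (not isolated), via episulfone 13 (not isolated)
Conditions: KOH/Al2O3, CBr2F2, t-BuOH–CH2Cl2, 0 °C to rt
Reagents that add atoms: none
Why: Base removes an α-proton of the sulfone and CBr2F2 transfers bromine to give 12; deprotonation at the other α-carbon and intramolecular 1,3-displacement of bromide give episulfone 13, which loses SO2 cheletropically to form the C4=C5 bond. The closest known reaction type is the in situ halogenative Ramberg–Bäcklund contraction of polyoxygenated thiepane 1,1-dioxides to conduritol-type cyclohexenes. The three-membered thiirane dioxide closes by 3-exo-tet, and the six-membered carbocycle is what remains of the seven-membered ring once sulfur is extruded. No stereocentre is created, because the alkene must be cis in the ring and the transient centres of 12 and 13 are destroyed, while C1, C2, C3 and C6 are spectators. The selectivity needed is 1,3-elimination over E1cB loss of the β-oxygens at C3 and C6, which is secured by their being poor leaving groups (silyl ether, acetal oxygen). Halogenation at either α-carbon leads to the same alkene, so no regiochemical issue arises.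

**Step 9**
Reactants: 14 tris-TBS cyclohexene
Product: 15 cyclohexene triol with free C2, C3 and C7 hydroxyls and the 1,6-O-isopropylidene acetal (C1 R, C2 S, C3 S, C6 R; O2, O3, O6 and C7 on one face, O1 on the other)
Conditions: TBAF, THF, 0 °C to rt
Reagents that add atoms: none
Why: Fluoride-mediated desilylation frees the three hydroxyls, while the acetonide, which is labile only to acid, stays.

**Step 10**
Reactants: 15 triol
Product: 16 C7 benzoate of 15 (C1 R, C2 S, C3 S, C6 R)
Conditions: BzCl (1.05 equiv), pyridine, CH2Cl2, −40 °C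
Reagents that add atoms: benzoyl chloride, O=C(Cl)c1ccccc1
Why: Kinetically controlled acylation, as the primary C7 hydroxyl is benzoylated much faster than the secondary C2 and C3 hydroxyls with one equivalent of acid chloride at low temperature.

**Step 11**
Reactants: 16 C7 benzoate diol
Product: 17 3,7-dibenzoate with inverted C3 and free C2 hydroxyl (C1 R, C2 S, C3 R, C6 R)
Conditions: PPh3, DIAD, BzOH, THF, 0 °C to rt
Reagents that add atoms: benzoic acid, OC(=O)c1ccccc1
Why: Mitsunobu esterification, in which benzoate displaces the activated allylic, pseudoaxial C3 oxygen with SN2 inversion from the open opposite face (sets the 2,3-trans C3 benzoate), while the non-allylic C2 hydroxyl next to quaternary C1 does not react.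

**Step 12**
Reactants: 17 dibenzoate alcohol
Product: 18 2-acetate 3,7-dibenzoate 1,6-O-isopropylidene acetal (C1 S, C2 S, C3 R, C6 R)
Conditions: Ac2O, pyridine, DMAP (cat.), CH2Cl2, rt
Reagents that add atoms: acetic anhydride, CC(=O)OC(C)=O
Why: DMAP-catalysed acetylation of the only free hydroxyl (C2), the C1 and C6 oxygens being tied up in the acetonide.

**Step 13**
Reactants: 18 protected target
Product: 19 [(1S,2S,3R,6R)-2-acetoxy-3-(benzoyloxy)-1,6-dihydroxycyclohex-4-en-1-yl]methyl benzoate (target)
Conditions: TFA–H2O (9:1), 0 °C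
Reagents that add atoms: none
Why: Acid hydrolysis of the strained trans-fused isopropylidene acetal liberates the C1 and C6 hydroxyls, while the three esters survive cold aqueous acid and no stereocentre is touched.

**Compound list**
1 | dimethyl (4S,5S)-2,2-dimethyl-1,3-dioxolane-4,5-dicarboxylate (dimethyl 2,3-O-isopropylidene-D-tartrate) | COC(=O)[C@H]1OC(C)(C)O[C@@H]1C(=O)OC | starting material
2 | (S)-2,2-dimethyl-1,3-dioxolane-4-carbaldehyde ((S)-glyceraldehyde acetonide) | O=C[C@@H]1COC(C)(C)O1 | starting material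
3 | lithium enolate of 1 (ketene acetal at C1, C6 unchanged) | COC(=O)[C@H]1OC(C)(C)OC1=C(OC)[O-].[Li+] | intermediate
4 | dimethyl (4R,5S)-4-[(S)-[(4S)-2,2-dimethyl-1,3-dioxolan-4-yl](hydroxy)methyl]-2,2-dimethyl-1,3-dioxolane-4,5-dicarboxylate | CC1(C)OC[C@H](O1)[C@H](O)[C@]2(OC(C)(C)O[C@@H]2C(=O)OC)C(=O)OC | intermediate
5 | (S)-[(4R,5R)-4,5-bis(hydroxymethyl)-2,2-dimethyl-1,3-dioxolan-4-yl][(4S)-2,2-dimethyl-1,3-dioxolan-4-yl]methanol | CC1(C)OC[C@H](O1)[C@H](O)[C@]2(OC(C)(C)O[C@@H]2CO)CO | intermediate
6 | (1S,2S)-1-[(4R,5R)-4,5-bis(hydroxymethyl)-2,2-dimethyl-1,3-dioxolan-4-yl]propane-1,2,3-triol | OC[C@H](O)[C@H](O)[C@]1(OC(C)(C)O[C@@H]1CO)CO | intermediate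
7 | (1S,2R)-3-bromo-1-[(4R,5S)-5-(bromomethyl)-4-(hydroxymethyl)-2,2-dimethyl-1,3-dioxolan-4-yl]propane-1,2-diol | BrC[C@H](O)[C@H](O)[C@]1(OC(C)(C)O[C@@H]1CBr)CO | intermediate
8 | tris-TBS ether of 7 (O2, O3, O7 silylated) | BrC[C@H](O[Si](C)(C)C(C)(C)C)[C@H](O[Si](C)(C)C(C)(C)C)[C@]1(OC(C)(C)O[C@@H]1CBr)CO[Si](C)(C)C(C)(C)C | intermediate
9 | sodium thiolate from 8 after the first displacement (sulfur on C4, bromide still on C5) | [Na+].[S-]C[C@H](O[Si](C)(C)C(C)(C)C)[C@H](O[Si](C)(C)C(C)(C)C)[C@]1(OC(C)(C)O[C@@H]1CBr)CO[Si](C)(C)C(C)(C)C | intermediate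
10 | thiepane, sulfur between C4 and C5; 1,6-O-isopropylidene; 2,3,7-tris-O-TBS (C1 S, C2 S, C3 R, C6 S) | C1[C@H](O[Si](C)(C)C(C)(C)C)[C@H](O[Si](C)(C)C(C)(C)C)[C@]2(OC(C)(C)O[C@@H]2CS1)CO[Si](C)(C)C(C)(C)C | intermediate
11 | thiepane 1,1-dioxide of 10 | C1[C@H](O[Si](C)(C)C(C)(C)C)[C@H](O[Si](C)(C)C(C)(C)C)[C@]2(OC(C)(C)O[C@@H]2CS1(=O)=O)CO[Si](C)(C)C(C)(C)C | intermediate
12 | α-bromo sulfone (bromine on C5, configuration there not controlled; the C4 regioisomer converges) | C1[C@H](O[Si](C)(C)C(C)(C)C)[C@H](O[Si](C)(C)C(C)(C)C)[C@]2(OC(C)(C)O[C@@H]2C(Br)S1(=O)=O)CO[Si](C)(C)C(C)(C)C | intermediate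
13 | episulfone (thiirane 1,1-dioxide cis-fused across C4–C5) | O=S1(=O)C2[C@H](O[Si](C)(C)C(C)(C)C)[C@H](O[Si](C)(C)C(C)(C)C)[C@]3(OC(C)(C)O[C@@H]3C12)CO[Si](C)(C)C(C)(C)C | intermediate
14 | cyclohex-4-ene, trans-fused 1,6-O-isopropylidene, 2,3,7-tris-O-TBS (C1 S, C2 S, C3 S, C6 R) | C1=C[C@H]2OC(C)(C)O[C@]2(CO[Si](C)(C)C(C)(C)C)[C@@H](O[Si](C)(C)C(C)(C)C)[C@H]1O[Si](C)(C)C(C)(C)C | intermediate
15 | cyclohexene triol, 1,6-O-isopropylidene (C1 R, C2 S, C3 S, C6 R) | C1=C[C@H]2OC(C)(C)O[C@]2(CO)[C@@H](O)[C@H]1O | intermediate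
16 | C7 benzoate of 15 (C1 R, C2 S, C3 S, C6 R) | C1=C[C@H]2OC(C)(C)O[C@]2(COC(=O)c3ccccc3)[C@@H](O)[C@H]1O | intermediate
17 | 3,7-dibenzoate, C3 inverted, free C2 hydroxyl (C1 R, C2 S, C3 R, C6 R) | C1=C[C@H]2OC(C)(C)O[C@]2(COC(=O)c3ccccc3)[C@@H](O)[C@@H]1OC(=O)c4ccccc4 | intermediate
18 | 2-acetate 3,7-dibenzoate 1,6-O-isopropylidene acetal (C1 S, C2 S, C3 R, C6 R) | C1=C[C@H]2OC(C)(C)O[C@]2(COC(=O)c3ccccc3)[C@@H](OC(C)=O)[C@@H]1OC(=O)c4ccccc4 | intermediate
19 | [(1S,2S,3R,6R)-2-acetoxy-3-(benzoyloxy)-1,6-dihydroxycyclohex-4-en-1-yl]methyl benzoate | CC(=O)O[C@H]1[C@H](OC(=O)c2ccccc2)C=C[C@@H](O)[C@@]1(O)COC(=O)c1ccccc1 | target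

**Totals.** Total step count: 13. Longest linear sequence: 13 steps (1 or 2 to 19).

**Steps most likely to fail**

Step 1. The aldol may lose facial control at the aldehyde (Felkin–Anh versus the alternative face, or a mismatched pairing with the enolate face), giving C2 epimers, and the enolate may suffer β-elimination on warming. The fallback sets C2 by reduction instead of by C–C bond formation. It sets out from 1 and 2, run as in step 1 without regard to C2 selectivity, which gives 4 together with the C2 epimer of 4 F1. Dess–Martin oxidation of the mixture converges both on the non-enolisable β-keto diester F2. Reduction with Zn(BH4)2 in Et2O at −20 °C under chelation through the C3 dioxolane oxygen should give the 2,3-anti alcohol, and the route is rejoined at 4.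

Step 4. The free pentaol may react beyond the two intended sites: the neopentyl C7 hydroxyl may close a tetrahydrofuran onto C5, or the C3/C4 pair may form an epoxide. The fallback differentiates the hydroxyls by protection before activation and sets out from 5. Trityl chloride in pyridine should take only the unhindered C5 hydroxyl and give the 5-O-trityl ether F3. TBSOTf with 2,6-lutidine then gives the 2,7-bis-TBS ether F4. Aqueous AcOH at 40 °C removes the trityl group and the terminal acetonide together to give the C3,C4,C5-triol F5. Appel bromination, now without a neopentyl competitor, gives the 4,5-dibromide F6, and silylation of its C3 hydroxyl rejoins the route at 8.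

Step 8. The α-sulfonyl carbanion may expel the β-oxygen at C3 or C6 (ring opening) faster than it is halogenated and cyclised, or the hindered α-carbons may halogenate too slowly. The fallback installs the halogen before the base step and sets out from 10. N-Chlorosuccinimide in CCl4 gives the α-chloro sulfide F7, and mCPBA then gives the α-chloro sulfone F8. KOt-Bu in THF at −78 °C, with short exposure to base, should then contract the ring through episulfone 13, and the route is rejoined at 14.

**Further compounds**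
F1 | step 1 | C2 epimer of 4 | CC1(C)OC[C@H](O1)[C@@H](O)[C@]2(OC(C)(C)O[C@@H]2C(=O)OC)C(=O)OC
F2 | step 1 | β-keto diester (C2 ketone of 4) | CC1(C)OC[C@H](O1)C(=O)[C@]2(OC(C)(C)O[C@@H]2C(=O)OC)C(=O)OC
F3 | step 4 | 5-O-trityl ether of 5 | CC1(C)OC[C@H](O1)[C@H](O)[C@]2(OC(C)(C)O[C@@H]2COC(c3ccccc3)(c4ccccc4)c5ccccc5)CO
F4 | step 4 | 2,7-bis-TBS ether of F3 | CC1(C)OC[C@H](O1)[C@H](O[Si](C)(C)C(C)(C)C)[C@]2(OC(C)(C)O[C@@H]2COC(c3ccccc3)(c4ccccc4)c5ccccc5)CO[Si](C)(C)C(C)(C)C
F5 | step 4 | C3,C4,C5-triol with TBS ethers at O2 and O7 | OC[C@H](O)[C@H](O[Si](C)(C)C(C)(C)C)[C@]1(OC(C)(C)O[C@@H]1CO)CO[Si](C)(C)C(C)(C)C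
F6 | step 4 | 4,5-dibromide with free C3 hydroxyl and TBS ethers at O2 and O7 | BrC[C@H](O)[C@H](O[Si](C)(C)C(C)(C)C)[C@]1(OC(C)(C)O[C@@H]1CBr)CO[Si](C)(C)C(C)(C)C
F7 | step 8 | α-chloro sulfide from 10 (chlorine on C5, configuration not controlled) | C1[C@H](O[Si](C)(C)C(C)(C)C)[C@H](O[Si](C)(C)C(C)(C)C)[C@]2(OC(C)(C)O[C@@H]2C(Cl)S1)CO[Si](C)(C)C(C)(C)C
F8 | step 8 | α-chloro sulfone | C1[C@H](O[Si](C)(C)C(C)(C)C)[C@H](O[Si](C)(C)C(C)(C)C)[C@]2(OC(C)(C)O[C@@H]2C(Cl)S1(=O)=O)CO[Si](C)(C)C(C)(C)C
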